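The constants are those of an exercise; what happens was integrated by code.

Set the side product against the partner, not against the clock.

    substrate → intermediate (k1 = 0.014 s⁻¹)
    partner + intermediate → target (k2 = 0.0094 M⁻¹ s⁻¹)
    2 intermediate → homo product (k3 = 0.0089 M⁻¹ s⁻¹)
    target → over-reaction product (k4 = 0.045 s⁻¹)
    intermediate → side product (k5 = 0.0077 s⁻¹)

| setting | Wednesday's | Tuesday's |
|---|---|---|
| substrate | 0.50 M | 0.50 M |
| partner | 0.550 M | 0.720 M |
| time | 20 min | 20 min |

- a species is counted by the substrate in it: one homo product counts as two
- two of one species on the left: rate k times its square, two consumed each time
- run time (Wednesday's): 20 min

1. which of these there is most of at the end, counted by the substrate in it, Wednesday's (intermediate / side product / over-reaction product / homo product)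
2. which of these there is most of at the end, counted by the substrate in it, Tuesday's (intermediate / side product / over-reaction product / homo product)
3. amount of the one of these that there is most of at the end, in percent of the substrate charged, Wednesday's
4. amount of the one of these that there is most of at the end, in percent of the substrate charged, Tuesday's

Divide the rate of the step to side product by the rate of the step that consumes partner. [intermediate] cancels, which leaves a ratio of two constants over [partner]. Name that ratio's constant part the crossover, 0.819 M: the [partner] at which both steps run equally fast, a selectivity factor in concentration units. Integrate once: side product formed = crossover × ln(charged [partner] / final [partner]).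

Now count the end as complete, since the run of 20 min far outlasts the substrate half-life of 0.825 min. The target half-life of 0.257 min is shorter still, so book captured intermediate as over-reaction product.

Try a frozen [partner] first. Wednesday's flask then sends 59.8% of the intermediate to side product. Object: the homo step also takes intermediate. Treat it as a tax on a plain chain. Wednesday's first-order loss of intermediate is 0.772 min⁻¹ and Tuesday's is 0.868 min⁻¹. Square the resulting [intermediate] profile and integrate. The reckoned tax is 18.0% on Wednesday's flask and 15.1% on Tuesday's.

Object again: [partner] falls during capture. Use a mean [partner], halfway through a first capture estimate. By this estimate Wednesday's flask captures 0.149 M, which leaves 52.2% as side product. By the same estimate Tuesday's flask captures 0.183 M, which leaves 48.3%. I commit to side product leading on both flasks.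

The forecast also names side product on Wednesday's flask and side product on Tuesday's, at 54% and 50%, a little above my figures. Its words: “the extra partner on Tuesday trims it by only a few points”.

Wednesday's flask ends with side product at 54.4%, and Tuesday's with side product at 49.6%. At 20.0 min, Wednesday's flask keeps 72% of its partner, and the crossover rule turns that reading into 54.4% side product. The neighbour flask with 2.2 M of partner stands above the crossover and keeps 85% of it. There the rule gives 27.3% against 27.3% found, and over-reaction product leads that flask at 67.6%.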